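**Retrosynthetic overview**
1. Target 12 ⇐ 11 by removal of three phenolic TBS groups.
2. 11 ⇐ aryl bromide 10 + iodohydrin 5: the C8–C1'' bond is made by a visible-light nickel/photoredox cross-electrophile coupling (key step).
3. 10 ⇐ (2S)-eriodictyol 6 by 7,3',4'-silylation, C6 iodination/C8 bromination and Stille prenylation at C6–I.
4. 5 ⇐ methyl (R)-glycerate acetonide 1 by MeMgBr addition, dehydration, acetonide cleavage and primary iodination.
5. No ring is built: rings A, B and the pyranone ring C come intact, with C2, from 6; the carbinol stereocenter comes from 1.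

Assumption: commercial (−)-eriodictyol 6 is the (2S)-enantiomer (ee checked by chiral HPLC before use); TBS = tert-butyldimethylsilyl; flavanone numbering O1, C2–C8, ring B 1'–6', side chain 1''–4''.

**Step 1**
Reactants: 1 methyl (4R)-2,2-dimethyl-1,3-dioxolane-4-carboxylate
Product: 2 2-[(4R)-2,2-dimethyl-1,3-dioxolan-4-yl]propan-2-ol
Conditions: MeMgBr (2.5 equiv), THF, 0 → 25 °C; aq. NH4Cl
Reagents that add atoms: methylmagnesium bromide, C[Mg]Br
Why: Double Grignard addition to the ester gives the tertiary carbinol, and the α-oxygenated stereocenter (the future carbinol carbon) is not touched by the fast, cold addition.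

**Step 2**
Reactants: 2 2-[(4R)-2,2-dimethyl-1,3-dioxolan-4-yl]propan-2-ol
Product: 3 (4S)-2,2-dimethyl-4-(prop-1-en-2-yl)-1,3-dioxolane
Conditions: Burgess reagent (1.3 equiv), THF, 40 °C; careful distillation (volatile product)
Reagents that add atoms: none
Why: Burgess syn-elimination of the tertiary sulfamate takes a methyl hydrogen, away from the oxygen-bearing carbon, as in dehydrations of 2-(2-hydroxyprop-2-yl) cyclic ethers to isopropenyl ethers; no bond to the stereocenter changes (the descriptor changes from R to S by priority only).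

**Step 3**
Reactants: 3 (4S)-2,2-dimethyl-4-(prop-1-en-2-yl)-1,3-dioxolane
Product: 5 (2S)-1-iodo-3-methylbut-3-en-2-ol, via (2S)-3-methylbut-3-ene-1,2-diol 4 (not isolated)
Conditions: PPTS (cat.), MeOH, 40 °C, then strip volatiles; PPh3, imidazole, I2 (1.05 equiv each), CH2Cl2, 0 °C, dark
Reagents that add atoms: iodine, II
Why: Acid-catalysed transketalisation frees the diol, and the Appel (Garegg–Samuelsson) iodination at 0 °C converts only the primary hydroxyl by SN2 at CH2, so the secondary carbinol keeps its configuration.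

**Step 4**
Reactants: 6 (2S)-eriodictyol
Product: 7 (2S)-7,3',4'-tri-O-TBS-eriodictyol
Conditions: TBSCl (3.3 equiv), imidazole (6 equiv), DMF, 0 → 25 °C
Reagents that add atoms: tert-butyldimethylsilyl chloride, CC(C)(C)[Si](C)(C)Cl
Why: The three unchelated phenols are silylated while the 5-OH, hydrogen-bonded to C4=O, stays free, and imidazole is too weak a base to open the flavanone to the chalcone, so C2 is not racemised.

**Step 5**
Reactants: 7 (2S)-7,3',4'-tri-O-TBS-eriodictyol
Product: 9 (2S)-8-bromo-6-iodo-7,3',4'-tri-O-TBS-eriodictyol, via (2S)-6-iodo-7,3',4'-tri-O-TBS-eriodictyol 8 (not isolated)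
Conditions: NIS (1.0 equiv), DMF, 0 → 25 °C, dark; then NBS (1.05 equiv), 0 → 25 °C
Reagents that add atoms: N-iodosuccinimide, O=C1CCC(=O)N1I; N-bromosuccinimide, O=C1CCC(=O)N1Br
Why: Electrophilic aromatic substitution on ring A, where a free chelated 5-OH next to a 7-O-substituent sends the first halogen to C6 (the known preference of 5-hydroxy-7-alkoxy flavonoids) and the second halogen can only enter the last free position C8; the silylated ring B is less activated.

**Step 6**
Reactants: 9 (2S)-8-bromo-6-iodo-7,3',4'-tri-O-TBS-eriodictyol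
Product: 10 (2S)-8-bromo-6-(3-methylbut-2-en-1-yl)-7,3',4'-tri-O-TBS-eriodictyol
Conditions: tributyl(3-methylbut-2-en-1-yl)stannane (1.3 equiv), Pd(PPh3)4 (5 mol %), toluene, 90 °C
Reagents that add atoms: tributyl(3-methylbut-2-en-1-yl)stannane, CCCC[Sn](CCCC)(CCCC)CC=C(C)C
Why: Stille coupling in which zerovalent palladium inserts into C–I far faster than into the hindered, electron-rich C–Br bond, and reductive elimination at the less substituted allyl terminus gives the linear prenyl group.

**Step 7**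
Reactants: 10 (2S)-8-bromo-6-(3-methylbut-2-en-1-yl)-7,3',4'-tri-O-TBS-eriodictyol; 5 (2S)-1-iodo-3-methylbut-3-en-2-ol
Product: 11 (2S)-8-[(2R)-2-hydroxy-3-methylbut-3-en-1-yl]-6-(3-methylbut-2-en-1-yl)-7,3',4'-tri-O-TBS-eriodictyol
Conditions: 5 (2 equiv), [Ir(dF(CF3)ppy)2(dtbbpy)]PF6 (2 mol %), NiBr2(MeOCH2CH2OMe) (10 mol %), 4,4'-dimethoxy-2,2'-bipyridine (12 mol %), (Me3Si)3SiH (1.5 equiv), 2,6-lutidine (2 equiv), DME, 450 nm LEDs, 25 °C
Reagents that add atoms: none
Why: Proposed new method: the silyl-radical nickel/photoredox cross-electrophile coupling is extended to two substrate types on which it has not been shown, a fully substituted aryl bromide flanked by two oxygen substituents inside an unprotected 5-hydroxyflavanone and an enantiopure unprotected iodohydrin; the excited iridium photocatalyst oxidises bromide, the bromine atom takes H from (Me3Si)3SiH, and the silyl radical abstracts iodine from 5 (much faster than bromine from 10 or addition to the alkenes) to give a primary β-hydroxyalkyl radical, which is trapped by the aryl nickel bromide (divalent nickel) formed from 10 and zerovalent nickel carrying the small, electron-rich dimethoxybipyridine, and reductive elimination from trivalent nickel forms the C8–C1'' bond; the carbinol carbon is never a reactive centre, so its configuration is carried over unchanged (S in 5 becomes R in 11 by priority change only), and the competing 1,2-vinyl shift of the homoallylic radical is slow because it needs 3-exo attack on the methyl-bearing alkene carbon; closest known reaction types are the nickel/photoredox silyl-radical coupling of aryl bromides with alkyl halides and the nickel-catalysed epoxide–aryl halide coupling, which runs through iodohydrin-derived β-hydroxyalkyl radicals.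

**Step 8**
Reactants: 11 (2S)-8-[(2R)-2-hydroxy-3-methylbut-3-en-1-yl]-6-(3-methylbut-2-en-1-yl)-7,3',4'-tri-O-TBS-eriodictyol
Product: 12 (2S)-2-(3,4-dihydroxyphenyl)-5,7-dihydroxy-8-[(2R)-2-hydroxy-3-methylbut-3-en-1-yl]-6-(3-methylbut-2-en-1-yl)-2,3-dihydro-4H-chromen-4-one (CNP0322081.2)
Conditions: TBAF (3.5 equiv), AcOH (3.5 equiv), THF, 0 °C
Reagents that add atoms: none
Why: Buffered fluoride cleaves the three aryl silyl ethers (Si–O to Si–F) without free base or acid, so C2 is not racemised through the chalcone and neither the prenyl group nor the allylic alcohol cyclises onto a phenol.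

**Compound list**
1 | methyl (4R)-2,2-dimethyl-1,3-dioxolane-4-carboxylate | COC(=O)[C@H]1COC(C)(C)O1 | starting material
2 | 2-[(4R)-2,2-dimethyl-1,3-dioxolan-4-yl]propan-2-ol | CC(C)(O)[C@H]1COC(C)(C)O1 | intermediate
3 | (4S)-2,2-dimethyl-4-(prop-1-en-2-yl)-1,3-dioxolane | C=C(C)[C@H]1COC(C)(C)O1 | intermediate
4 | (2S)-3-methylbut-3-ene-1,2-diol | C=C(C)[C@H](O)CO | intermediate
5 | (2S)-1-iodo-3-methylbut-3-en-2-ol | C=C(C)[C@H](O)CI | intermediate
6 | (2S)-eriodictyol, (2S)-2-(3,4-dihydroxyphenyl)-5,7-dihydroxy-2,3-dihydro-4H-chromen-4-one | Oc1cc(O)c2c(c1)O[C@H](c1ccc(O)c(O)c1)CC2=O | starting material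
7 | (2S)-2-{3,4-bis[(tert-butyldimethylsilyl)oxy]phenyl}-7-[(tert-butyldimethylsilyl)oxy]-5-hydroxy-2,3-dihydro-4H-chromen-4-one | CC(C)(C)[Si](C)(C)Oc1cc(O)c2c(c1)O[C@H](c1ccc(O[Si](C)(C)C(C)(C)C)c(O[Si](C)(C)C(C)(C)C)c1)CC2=O | intermediate
8 | 6-iodo derivative of 7 | CC(C)(C)[Si](C)(C)Oc1c(I)c(O)c2c(c1)O[C@H](c1ccc(O[Si](C)(C)C(C)(C)C)c(O[Si](C)(C)C(C)(C)C)c1)CC2=O | intermediate
9 | 8-bromo-6-iodo derivative of 7 | CC(C)(C)[Si](C)(C)Oc1c(I)c(O)c2c(c1Br)O[C@H](c1ccc(O[Si](C)(C)C(C)(C)C)c(O[Si](C)(C)C(C)(C)C)c1)CC2=O | intermediate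
10 | 8-bromo-6-(3-methylbut-2-en-1-yl) derivative of 7 | CC(C)(C)[Si](C)(C)Oc1c(CC=C(C)C)c(O)c2c(c1Br)O[C@H](c1ccc(O[Si](C)(C)C(C)(C)C)c(O[Si](C)(C)C(C)(C)C)c1)CC2=O | intermediate
11 | 8-[(2R)-2-hydroxy-3-methylbut-3-en-1-yl]-6-(3-methylbut-2-en-1-yl) derivative of 7 | CC(C)(C)[Si](C)(C)Oc1c(CC=C(C)C)c(O)c2c(c1C[C@@H](O)C(C)=C)O[C@H](c1ccc(O[Si](C)(C)C(C)(C)C)c(O[Si](C)(C)C(C)(C)C)c1)CC2=O | intermediate
12 | (2S)-2-(3,4-dihydroxyphenyl)-5,7-dihydroxy-8-[(2R)-2-hydroxy-3-methylbut-3-en-1-yl]-6-(3-methylbut-2-en-1-yl)-2,3-dihydro-4H-chromen-4-one | C=C(C)[C@H](O)Cc1c(O)c(CC=C(C)C)c(O)c2c1O[C@H](c1ccc(O)c(O)c1)CC2=O | target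

**Step count and risks**
Total steps: 8. Longest linear sequence: 5 (steps 4–8 from 6, or steps 1–3, 7, 8 from 1).

Three steps most likely to fail:

Step 7 (the proposed new coupling). Risks are slow oxidative addition at the doubly ortho-substituted C8–Br, photocatalyst quenching by the phenol, and rearrangement of the homoallylic radical. The fallback is known chemistry and sets out from 5 and 10. Alcohol 5 is silylated (TBSOTf, 2,6-lutidine, CH2Cl2, −78 °C) to tert-butyl{[(2S)-1-iodo-3-methylbut-3-en-2-yl]oxy}dimethylsilane F1. F1 is joined to 10 by the established thermal nickel reductive cross-electrophile coupling of aryl bromides with primary alkyl iodides (NiI2, 4,4'-dimethoxy-2,2'-bipyridine, NaI, pyridine, Mn powder, DMPU, 60 °C). This uses no light, photocatalyst or silyl radical, and Mn is chosen over Zn so that no β-silyloxy alkylzinc forms and eliminates. The product is (2S)-8-[(2R)-2-(TBS-oxy)-3-methylbut-3-en-1-yl]-6-(3-methylbut-2-en-1-yl)-7,3',4'-tri-O-TBS-eriodictyol F2. TBAF/AcOH in THF at 25 °C (longer) removes all four silyl groups and the fallback comes back to the route at 12. This fallback still relies on oxidative addition of nickel at C8–Br and on the same alkyl radical.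

Step 5 (regiochemistry of the first halogenation). If iodination of 7 is not clean for C6, the fallback sets out from 7 and fixes the order of entry with a temporary O5 group. Mitsunobu allylation of the chelated 5-OH (allyl alcohol, PPh3, DIAD, THF, 0 → 25 °C) gives (2S)-5-O-allyl-7,3',4'-tri-O-TBS-eriodictyol F3. With O5 alkylated, NBS (DMF, 0 °C) brominates the less hindered C8 between O1 and the 7-silyloxy group, giving (2S)-5-O-allyl-8-bromo-7,3',4'-tri-O-TBS-eriodictyol F4. Pd(PPh3)4/morpholine (THF, 25 °C) removes the allyl group to give (2S)-8-bromo-7,3',4'-tri-O-TBS-eriodictyol F5. NIS (DMF) then iodinates the only free ring A position, C6, and the fallback comes back at 9.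

Step 6 (Stille prenylation: α/γ selectivity and I-versus-Br selectivity). The fallback sets out from 9. Stille coupling with allyltributylstannane (Pd(PPh3)4, toluene, 90 °C), which has no regiochemical ambiguity in the allyl unit, gives (2S)-6-allyl-8-bromo-7,3',4'-tri-O-TBS-eriodictyol F6. Cross-metathesis with excess 2-methyl-2-butene (second-generation Grubbs catalyst RuCl2(=CHPh)(PCy3)(H2IMes), CH2Cl2, 40 °C) turns allyl into prenyl and the fallback comes back at 10.

**Further compounds**
F1 | step 7 | tert-butyl{[(2S)-1-iodo-3-methylbut-3-en-2-yl]oxy}dimethylsilane | C=C(C)[C@H](O[Si](C)(C)C(C)(C)C)CI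
F2 | step 7 | (2S)-8-[(2R)-2-(TBS-oxy)-3-methylbut-3-en-1-yl]-6-(3-methylbut-2-en-1-yl)-7,3',4'-tri-O-TBS-eriodictyol | CC(C)(C)[Si](C)(C)Oc1c(CC=C(C)C)c(O)c2c(c1C[C@@H](O[Si](C)(C)C(C)(C)C)C(C)=C)O[C@H](c1ccc(O[Si](C)(C)C(C)(C)C)c(O[Si](C)(C)C(C)(C)C)c1)CC2=O
F3 | step 5 | (2S)-5-O-allyl-7,3',4'-tri-O-TBS-eriodictyol | CC(C)(C)[Si](C)(C)Oc1cc(OCC=C)c2c(c1)O[C@H](c1ccc(O[Si](C)(C)C(C)(C)C)c(O[Si](C)(C)C(C)(C)C)c1)CC2=O
F4 | step 5 | (2S)-5-O-allyl-8-bromo-7,3',4'-tri-O-TBS-eriodictyol | CC(C)(C)[Si](C)(C)Oc1cc(OCC=C)c2c(c1Br)O[C@H](c1ccc(O[Si](C)(C)C(C)(C)C)c(O[Si](C)(C)C(C)(C)C)c1)CC2=O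
F5 | step 5 | (2S)-8-bromo-7,3',4'-tri-O-TBS-eriodictyol | CC(C)(C)[Si](C)(C)Oc1cc(O)c2c(c1Br)O[C@H](c1ccc(O[Si](C)(C)C(C)(C)C)c(O[Si](C)(C)C(C)(C)C)c1)CC2=O
F6 | step 6 | (2S)-6-allyl-8-bromo-7,3',4'-tri-O-TBS-eriodictyol | CC(C)(C)[Si](C)(C)Oc1c(CC=C)c(O)c2c(c1Br)O[C@H](c1ccc(O[Si](C)(C)C(C)(C)C)c(O[Si](C)(C)C(C)(C)C)c1)CC2=O
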